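**Plan**

- Retrosynthetic cuts, in order: C15=C15′ (Wittig reaction of the C20 lactone aldehyde 28 with the (3R)-3-hydroxyretinyl phosphonium salt 42), C11=C12 (loss of silanol), the ring alkene C9=C10 of the lactone (ring-closing metathesis), the ester bond C19–O, C8–C9 (reductive alkylation of Meldrum's acid), C11–C12 (alkoxyallylboration) and C6–C7 (Claisen rearrangement).
- Enabling feature: in the five-membered lactone ring (C9, C10, C11, O, C19) the alkene lies between C9, which carries the C8 chain, and C10, an unsubstituted CH. It can therefore be cut back to an acrylate =CH2 and a vinyl =CH2 that recombine with loss of ethylene.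
- Forward: rings A and B come from the cyclohexenone starting materials. Ring A with its C7–C8 arm is extended to a malonate and esterified with the C10–C15 vinyl carbinol. The lactone is the only ring formed (step 14). Elimination gives the (Z)-ylidene lactone, and a C20 + C20 Wittig reaction with the ring B half completes the chain.
- Stereochemistry: C6 from a CBS reduction relayed by a suprafacial Johnson–Claisen rearrangement; C3 from substrate-controlled hydride delivery; C3′ from asymmetric transfer hydrogenation of ketoisophorone. C11 and C12 are temporary. Chain alkenes are E from the building blocks and by equilibration; C11=C12 is Z by thermodynamic preference.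

Key step: step 14

Remark: allyl 4-methoxybenzyl ether (16) is assumed to be a catalogue compound; if it is not, it is one Williamson etherification from allyl alcohol.

Conventions: atom numbers are carotenoid locants (ring A C1–C6, chain C7–C15, lactone carbonyl C19, primed numbers for the ring B half). TBS = tert-butyldimethylsilyl, TES = triethylsilyl, PMB = 4-methoxybenzyl, Ipc = isopinocampheyl from (+)-α-pinene, RA = (1R,4R)-4-(TBSO)-2,6,6-trimethylcyclohex-2-en-1-yl.

**Route**

Step 1
Reactants: 1 2,4,4-trimethylcyclohex-2-en-1-one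
Product: 2 (1S)-2,4,4-trimethylcyclohex-2-en-1-ol
Conditions: (R)-2-methyl-CBS-oxazaborolidine (10 mol%), BH3·SMe2, THF, −20 °C; MeOH, aq. work-up
Reagents that add atoms: none
Why: Corey–Bakshi–Shibata reduction: with the methyl-bearing alkene arm acting as the large substituent, the (R)-oxazaborolidine–borane complex should deliver hydride to the face that gives the (S)-allylic alcohol, the stereocentre that is relayed to C6 in step 2.

Step 2
Reactants: 2 (1S)-2,4,4-trimethylcyclohex-2-en-1-ol; 3 triethyl orthoacetate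
Product: 5 ethyl 2-[(1R)-2,6,6-trimethylcyclohex-2-en-1-yl]acetate, via mixed ketene acetal 4 (not isolated)
Conditions: CH3C(OEt)3 (excess), EtCO2H (cat.), 140 °C, EtOH distilled off
Reagents that add atoms: none
Why: Johnson–Claisen rearrangement: the ketene acetal 4 formed by alcohol exchange rearranges suprafacially across the ring, so the C–O configuration of 2 is transferred to the new C6–C7 bond (6R) while the alkene shifts to C4=C5.

Step 3
Reactants: 5 ethyl 2-[(1R)-2,6,6-trimethylcyclohex-2-en-1-yl]acetate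
Product: 6 ethyl 2-[(1R)-2,6,6-trimethyl-4-oxocyclohex-2-en-1-yl]acetate
Conditions: t-BuOOH (70% aq.), NaOCl (aq.), K2CO3, MeCN, 0 °C
Reagents that add atoms: tert-butyl hydroperoxide, CC(C)(C)OO
Why: Radical allylic oxidation by tert-butyl hydroperoxide should convert the only unhindered allylic methylene (C3) into the enone carbonyl, as on α-ionone-type rings, because the tertiary allylic C6–H is shielded by the gem-dimethyl group and its own side chain.

Step 4
Reactants: 6 ethyl 2-[(1R)-2,6,6-trimethyl-4-oxocyclohex-2-en-1-yl]acetate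
Product: 7 ethyl 2-[(1R,4R)-4-hydroxy-2,6,6-trimethylcyclohex-2-en-1-yl]acetate
Conditions: LiBH(s-Bu)3, THF, −78 °C; H2O
Reagents that add atoms: none
Why: Hydride 1,2-reduction of a β,β-disubstituted enone with a bulky trialkylborohydride: attack on C3 should come anti to the axial C1 methyl group, on the face of the pseudoaxial C6 side chain, which places the new hydroxyl trans to that chain (3R) and leaves the ester untouched at low temperature.

Step 5
Reactants: 7 ethyl 2-[(1R,4R)-4-hydroxy-2,6,6-trimethylcyclohex-2-en-1-yl]acetate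
Product: 8 ethyl 2-(RA)acetate
Conditions: TBSCl, imidazole, DMF, rt
Reagents that add atoms: tert-butyldimethylsilyl chloride, CC(C)(C)[Si](C)(C)Cl
Why: Imidazole-promoted silylation of the secondary alcohol gives a silyl ether that withstands every later step up to the fluoride treatment of step 16.

Step 6
Reactants: 8 ethyl 2-(RA)acetate
Product: 9 2-(RA)acetaldehyde
Conditions: i-Bu2AlH (1.1 equiv), CH2Cl2, −78 °C; aq. potassium sodium tartrate
Reagents that add atoms: none
Why: Partial reduction of the ester by i-Bu2AlH at −78 °C stops at the aluminium hemiacetal, which releases the aldehyde only on work-up.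

Step 7
Reactants: 9 2-(RA)acetaldehyde; 10 Meldrum's acid (2,2-dimethyl-1,3-dioxane-4,6-dione)
Product: 12 5-[2-(RA)ethyl]-2,2-dimethyl-1,3-dioxane-4,6-dione, via alkylidene Meldrum's acid 11 (not isolated)
Conditions: diethyl 2,6-dimethyl-1,4-dihydropyridine-3,5-dicarboxylate (Hantzsch ester), L-proline (cat.), CH2Cl2, rt
Reagents that add atoms: none
Why: Organocatalytic reductive alkylation: Knoevenagel condensation gives the alkylidene 11, which the Hantzsch ester reduces by conjugate hydride transfer, so Meldrum's acid is monoalkylated cleanly and the C8–C9 bond is formed.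

Step 8
Reactants: 13 2-(TBSO)acetaldehyde; 14 2-(triphenylphosphoranylidene)propanal
Product: 15 (2E)-4-(TBSO)-2-methylbut-2-enal
Conditions: toluene, 80 °C
Reagents that add atoms: none
Why: Wittig olefination with a stabilised formyl ylide, which is expected to give the (E)-enal.

Step 9
Reactants: 15 (2E)-4-(TBSO)-2-methylbut-2-enal; 16 allyl 4-methoxybenzyl ether
Product: 19 (3R,4R,5E)-7-(TBSO)-3-(PMBO)-5-methylhepta-1,5-dien-4-ol, via allylborane 17 (not isolated), via borinate ester 18 (not isolated)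
Conditions: 16, s-BuLi, THF, −78 °C; (−)-Ipc2BOMe; BF3·OEt2; 15, −78 °C; then NaOH, H2O2, 0 °C to rt
Reagents that add atoms: none
Why: Brown alkoxyallylboration: the (Z)-γ-alkoxyallylborane 17 adds through a chair-like six-membered transition state to give the syn adduct, the isopinocampheyl groups selecting the aldehyde face, so that C11 and C12 (both R) are set in one operation only to give a single, well-defined compound and are erased in step 15.

Step 10
Reactants: 19 (3R,4R,5E)-7-(TBSO)-3-(PMBO)-5-methylhepta-1,5-dien-4-ol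
Product: 20 (3R,4R,5E)-4,7-bis(TBSO)-3-(PMBO)-5-methylhepta-1,5-diene
Conditions: TBSOTf, 2,6-lutidine, CH2Cl2, −78 to 0 °C
Reagents that add atoms: tert-butyldimethylsilyl trifluoromethanesulfonate, CC(C)(C)[Si](C)(C)OS(=O)(=O)C(F)(F)F
Why: Silylation of the hindered allylic alcohol with the silyl triflate and a non-nucleophilic base.

Step 11
Reactants: 20 (3R,4R,5E)-4,7-bis(TBSO)-3-(PMBO)-5-methylhepta-1,5-diene
Product: 21 (3R,4R,5E)-4,7-bis(TBSO)-5-methylhepta-1,5-dien-3-ol
Conditions: DDQ, CH2Cl2/pH 7 buffer, 0 °C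
Reagents that add atoms: none
Why: Oxidative cleavage of the 4-methoxybenzyl ether by DDQ (hydride abstraction from the electron-rich benzylic position, then hydrolysis), which spares silyl ethers and isolated alkenes.

Step 12
Reactants: 12 5-[2-(RA)ethyl]-2,2-dimethyl-1,3-dioxane-4,6-dione; 21 (3R,4R,5E)-4,7-bis(TBSO)-5-methylhepta-1,5-dien-3-ol
Product: 22 3-{[(3R,4R,5E)-4,7-bis(TBSO)-5-methylhepta-1,5-dien-3-yl]oxy}-3-oxo-2-[2-(RA)ethyl]propanoic acid (both C9 epimers)
Conditions: toluene, 90 °C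
Reagents that add atoms: none
Why: Thermal alcoholysis of a 5-monoalkyl Meldrum's acid: the carbinol opens the dioxanedione and acetone is lost, which gives the malonic half-ester without a coupling reagent, C9 arising as both epimers because it becomes sp2 in step 13.

Step 13
Reactants: 22 malonic half-ester
Product: 24 (3R,4R,5E)-4,7-bis(TBSO)-5-methylhepta-1,5-dien-3-yl 2-methylidene-4-(RA)butanoate, via Mannich base 23 (not isolated)
Conditions: (CH2O)n, Et2NH, THF, 65 °C
Reagents that add atoms: formaldehyde (as paraformaldehyde), C=O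
Why: Decarboxylative Mannich methylenation: the half-ester condenses with formaldehyde and diethylamine to the Mannich base 23, which loses CO2 and the amine to give the 2-substituted acrylate.

Step 14
Reactants: 24 (3R,4R,5E)-4,7-bis(TBSO)-5-methylhepta-1,5-dien-3-yl 2-methylidene-4-(RA)butanoate
Product: 25 (5R)-5-[(1R,2E)-1,4-bis(TBSO)-2-methylbut-2-en-1-yl]-3-[2-(RA)ethyl]furan-2(5H)-one
Conditions: second-generation Grubbs catalyst (H2IMes)(PCy3)Cl2Ru=CHPh (10 mol%, in portions), toluene (2 mM), 80 °C, argon purge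
Reagents that add atoms: none
Why: The ruthenium benzylidene first exchanges onto the monosubstituted vinyl group (C10), the only unhindered alkene that is not electron-poor, and the resulting alkylidene adds intramolecularly across the 1,1-disubstituted acrylate alkene at C9 to give a ruthenacyclobutane whose cycloreversion forms C9=C10 and a ruthenium methylidene that carries the chain, the two lost carbons leaving as ethylene. The closest known reaction type is the ring-closing metathesis of 2-substituted acrylates of allylic alcohols to 3-substituted butenolides with second-generation ruthenium catalysts. The single ring closed is the five-membered unsaturated lactone (C9, C10, C11, O, C19), closed by alkene–alkene metathesis with the new double bond inside the ring and therefore necessarily cis. No stereocentre is created, and C11 and C12 pass through unchanged. The step needs chemoselectivity for the two terminal alkenes over the trisubstituted C4=C5 and C13=C14 alkenes, which their substitution secures (engaging C13 would require a cyclobutene or a tetrasubstituted six-ring alkene), and ring closure over dimerisation, which high dilution and continuous removal of ethylene secure.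

Step 15
Reactants: 25 (5R)-5-[(1R,2E)-1,4-bis(TBSO)-2-methylbut-2-en-1-yl]-3-[2-(RA)ethyl]furan-2(5H)-one
Product: 26 (5Z)-5-[(2E)-4-(TBSO)-2-methylbut-2-en-1-ylidene]-3-[2-(RA)ethyl]furan-2(5H)-one
Conditions: DBU, CH2Cl2, 0 °C to rt
Reagents that add atoms: none
Why: E1cB elimination: DBU removes the acidic hydrogen on C11 to give a 2-oxidofuran, which expels the allylic silyloxide from C12, and the (Z)-ylidene isomer, free of strain between C13 and the C10 hydrogen, is expected to prevail while both temporary stereocentres vanish.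

Step 16
Reactants: 26 (5Z)-5-[(2E)-4-(TBSO)-2-methylbut-2-en-1-ylidene]-3-[2-(RA)ethyl]furan-2(5H)-one
Product: 27 (5Z)-5-[(2E)-4-hydroxy-2-methylbut-2-en-1-ylidene]-3-{2-[(1R,4R)-4-hydroxy-2,6,6-trimethylcyclohex-2-en-1-yl]ethyl}furan-2(5H)-one
Conditions: HF·pyridine, pyridine, THF, 0 °C to rt
Reagents that add atoms: none
Why: Desilylation with pyridine-buffered HF·pyridine, chosen because it is neither basic enough to open the enol lactone nor acidic enough to ionise the allylic C3 alcohol.

Step 17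
Reactants: 27 lactone diol
Product: 28 (2E)-4-[(2Z)-4-{2-[(1R,4R)-4-hydroxy-2,6,6-trimethylcyclohex-2-en-1-yl]ethyl}-5-oxofuran-2(5H)-ylidene]-3-methylbut-2-enal
Conditions: TEMPO (10 mol%), PhI(OAc)2, CH2Cl2, rt
Reagents that add atoms: none
Why: Oxoammonium-mediated (TEMPO) oxidation with PhI(OAc)2 as terminal oxidant, which is selective for the primary allylic alcohol over the secondary ring alcohol, whereas MnO2 would also oxidise the allylic C3 hydroxyl.

Step 18
Reactants: 29 ketoisophorone (2,6,6-trimethylcyclohex-2-ene-1,4-dione)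
Product: 30 (4S)-4-hydroxy-2,6,6-trimethylcyclohex-2-en-1-one
Conditions: Ru(p-cymene)[(S,S)-TsDPEN] (0.5 mol%), i-PrOH, rt
Reagents that add atoms: none
Why: Noyori-type asymmetric transfer hydrogenation: only the unhindered C4 carbonyl is reduced, and with the alkene arm taking the place of the aryl group of aryl ketones the (S,S)-catalyst should give the (4S)-alcohol, which becomes the (3′R)-centre of ring B.

Step 19
Reactants: 30 (4S)-4-hydroxy-2,6,6-trimethylcyclohex-2-en-1-one
Product: 31 (4S)-2,6,6-trimethyl-4-(TESO)cyclohex-2-en-1-one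
Conditions: TESCl, imidazole, CH2Cl2, 0 °C
Reagents that add atoms: chlorotriethylsilane, CC[Si](CC)(CC)Cl
Why: Silylation gives a triethylsilyl ether that is stable to hydride and to palladium catalysis but is cleaved by methanolic acid in step 23.

Step 20
Reactants: 31 (4S)-2,6,6-trimethyl-4-(TESO)cyclohex-2-en-1-one
Product: 33 (4R)-2,6,6-trimethyl-4-(TESO)cyclohex-1-en-1-yl trifluoromethanesulfonate, via lithium enolate 32 (not isolated)
Conditions: LiBH(s-Bu)3, THF, −78 °C; then PhNTf2, −78 °C to rt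
Reagents that add atoms: N-phenylbis(trifluoromethanesulfonimide), O=S(=O)(N(c1ccccc1)S(=O)(=O)C(F)(F)F)C(F)(F)F
Why: Conjugate reduction of an enone with no substituent on the β-carbon by LiBH(s-Bu)3, whose 1,2-addition is blocked by the gem-dimethyl group, followed by O-sulfonylation of the regiodefined enolate 32, which fixes the ring alkene at C5′=C6′.

Step 21
Reactants: 34 (2E)-3-methylpent-2-en-4-yn-1-ol
Product: 35 (2E,4E)-3-methyl-5-(tributylstannyl)penta-2,4-dien-1-ol
Conditions: Bu3SnH, PdCl2(PPh3)2 (2 mol%), THF, 0 °C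
Reagents that add atoms: tributyltin hydride, CCCC[SnH](CCCC)CCCC
Why: Palladium-catalysed syn-hydrostannation of the terminal alkyne of a conjugated enyne, which places tin on the terminal carbon and gives the (4E)-stannane.

Step 22
Reactants: 33 (4R)-2,6,6-trimethyl-4-(TESO)cyclohex-1-en-1-yl trifluoromethanesulfonate; 35 (2E,4E)-3-methyl-5-(tributylstannyl)penta-2,4-dien-1-ol
Product: 36 (2E,4E)-3-methyl-5-[(4R)-2,6,6-trimethyl-4-(TESO)cyclohex-1-en-1-yl]penta-2,4-dien-1-ol
Conditions: Pd2(dba)3 (2.5 mol%), AsPh3 (20 mol%), NMP, 60 °C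
Reagents that add atoms: none
Why: Stille cross-coupling of a hindered cyclohexenyl triflate with an alkenylstannane, with triphenylarsine as a weakly bound ligand to speed transmetalation, both alkene geometries being retained.

Step 23
Reactants: 36 (2E,4E)-3-methyl-5-[(4R)-2,6,6-trimethyl-4-(TESO)cyclohex-1-en-1-yl]penta-2,4-dien-1-ol
Product: 38 {(2E,4E)-5-[(4R)-4-hydroxy-2,6,6-trimethylcyclohex-1-en-1-yl]-3-methylpenta-2,4-dien-1-yl}triphenylphosphonium bromide, via desilylated diol 37 (not isolated)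
Conditions: PPh3·HBr, MeOH, rt
Reagents that add atoms: triphenylphosphine hydrobromide, Br.c1ccc(cc1)P(c1ccccc1)c1ccccc1
Why: Acid methanolysis of the silyl ether to diol 37 and SN1-type displacement of the doubly allylic primary hydroxyl by triphenylphosphine at the chain terminus, the usual entry to C15 Wittig salts of the retinoid series.

Step 24
Reactants: 38 C15 phosphonium bromide; 39 (2E)-4-acetoxy-2-methylbut-2-enal
Product: 41 (2E,4E,6E,8E)-9-[(4R)-4-hydroxy-2,6,6-trimethylcyclohex-1-en-1-yl]-3,7-dimethylnona-2,4,6,8-tetraen-1-yl acetate, via phosphorus ylide 40 (not isolated)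
Conditions: 1,2-epoxybutane, EtOH, reflux
Reagents that add atoms: none
Why: Wittig olefination under neutral conditions: bromide opens 1,2-epoxybutane to an alkoxide that generates ylide 40 without touching the acetate, and the all-E ester is taken on after crystallisation of the E/Z mixture formed at C11′=C12′.

Step 25
Reactants: 41 (3R)-3-hydroxyretinyl acetate
Product: 42 {(2E,4E,6E,8E)-9-[(4R)-4-hydroxy-2,6,6-trimethylcyclohex-1-en-1-yl]-3,7-dimethylnona-2,4,6,8-tetraen-1-yl}triphenylphosphonium bromide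
Conditions: PPh3·HBr, MeOH, rt, dark
Reagents that add atoms: triphenylphosphine hydrobromide, Br.c1ccc(cc1)P(c1ccccc1)c1ccccc1
Why: Ionisation of the polyenylic acetate by HBr to the delocalised retinyl-type cation and capture by triphenylphosphine at the terminal carbon, the standard route from retinyl esters to their Wittig salts.

Step 26
Reactants: 28 C20 lactone aldehyde; 42 C20 phosphonium bromide
Product: 44 CNP0242041.1, via phosphorus ylide 43 (not isolated)
Conditions: 1,2-epoxybutane, EtOH/CH2Cl2, reflux, dark; then heptane, 80 °C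
Reagents that add atoms: none
Why: Wittig olefination forming C15=C15′ under the same neutral conditions, which leave the enol lactone and both free hydroxyls intact, followed by thermal equilibration of the central Z isomer to the all-E polyene.

**Compound list**

1 | 2,4,4-trimethylcyclohex-2-en-1-one | CC1=CC(C)(C)CCC1=O | starting material
2 | (1S)-2,4,4-trimethylcyclohex-2-en-1-ol | CC1=CC(C)(C)CC[C@@H]1O | intermediate
3 | triethyl orthoacetate | CCOC(C)(OCC)OCC | starting material
4 | 1-ethoxyethenyl (1S)-2,4,4-trimethylcyclohex-2-en-1-yl ether (mixed ketene acetal) | C=C(OCC)O[C@H]1CCC(C)(C)C=C1C | intermediate (not isolated)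
5 | ethyl 2-[(1R)-2,6,6-trimethylcyclohex-2-en-1-yl]acetate | CC1=CCCC(C)(C)[C@H]1CC(=O)OCC | intermediate
6 | ethyl 2-[(1R)-2,6,6-trimethyl-4-oxocyclohex-2-en-1-yl]acetate | CC1=CC(=O)CC(C)(C)[C@H]1CC(=O)OCC | intermediate
7 | ethyl 2-[(1R,4R)-4-hydroxy-2,6,6-trimethylcyclohex-2-en-1-yl]acetate | CC1=C[C@H](O)CC(C)(C)[C@H]1CC(=O)OCC | intermediate
8 | ethyl 2-[(1R,4R)-4-(TBSO)-2,6,6-trimethylcyclohex-2-en-1-yl]acetate | CC1=C[C@H](O[Si](C)(C)C(C)(C)C)CC(C)(C)[C@H]1CC(=O)OCC | intermediate
9 | 2-[(1R,4R)-4-(TBSO)-2,6,6-trimethylcyclohex-2-en-1-yl]acetaldehyde | CC1=C[C@H](O[Si](C)(C)C(C)(C)C)CC(C)(C)[C@H]1CC=O | intermediate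
10 | Meldrum's acid (2,2-dimethyl-1,3-dioxane-4,6-dione) | CC1(C)OC(=O)CC(=O)O1 | starting material
11 | 5-{2-[(1R,4R)-4-(TBSO)-2,6,6-trimethylcyclohex-2-en-1-yl]ethylidene}-2,2-dimethyl-1,3-dioxane-4,6-dione | CC1=C[C@H](O[Si](C)(C)C(C)(C)C)CC(C)(C)[C@H]1CC=C1C(=O)OC(C)(C)OC1=O | intermediate (not isolated)
12 | 5-{2-[(1R,4R)-4-(TBSO)-2,6,6-trimethylcyclohex-2-en-1-yl]ethyl}-2,2-dimethyl-1,3-dioxane-4,6-dione | CC1=C[C@H](O[Si](C)(C)C(C)(C)C)CC(C)(C)[C@H]1CCC1C(=O)OC(C)(C)OC1=O | intermediate
13 | 2-(tert-butyldimethylsilyloxy)acetaldehyde | CC(C)(C)[Si](C)(C)OCC=O | starting material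
14 | 2-(triphenylphosphoranylidene)propanal | CC(C=O)=P(c1ccccc1)(c1ccccc1)c1ccccc1 | starting material
15 | (2E)-4-(TBSO)-2-methylbut-2-enal | CC(C)(C)[Si](C)(C)OC/C=C(\C)C=O | intermediate
16 | allyl 4-methoxybenzyl ether | C=CCOCc1ccc(OC)cc1 | starting material
17 | [(2Z)-3-(PMBO)prop-2-en-1-yl]bis(isopinocampheyl)borane | COc1ccc(CO/C=C\CB([C@@H]2C[C@@H]3C[C@H]([C@H]2C)C3(C)C)[C@@H]2C[C@@H]3C[C@H]([C@H]2C)C3(C)C)cc1 | intermediate (not isolated)
18 | bis(isopinocampheyl)borinic ester of alcohol 19 (B–O at C12) | CC(C)(C)[Si](C)(C)OC/C=C(\C)[C@@H](OB([C@@H]1C[C@@H]2C[C@H]([C@H]1C)C2(C)C)[C@@H]1C[C@@H]2C[C@H]([C@H]1C)C2(C)C)[C@H](OCc1ccc(OC)cc1)C=C | intermediate (not isolated)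
19 | (3R,4R,5E)-7-(TBSO)-3-(PMBO)-5-methylhepta-1,5-dien-4-ol | CC(C)(C)[Si](C)(C)OC/C=C(\C)[C@@H](O)[C@H](OCc1ccc(OC)cc1)C=C | intermediate
20 | (3R,4R,5E)-4,7-bis(TBSO)-3-(PMBO)-5-methylhepta-1,5-diene | CC(C)(C)[Si](C)(C)OC/C=C(\C)[C@@H](O[Si](C)(C)C(C)(C)C)[C@H](OCc1ccc(OC)cc1)C=C | intermediate
21 | (3R,4R,5E)-4,7-bis(TBSO)-5-methylhepta-1,5-dien-3-ol | CC(C)(C)[Si](C)(C)OC/C=C(\C)[C@@H](O[Si](C)(C)C(C)(C)C)[C@H](O)C=C | intermediate
22 | 3-{[(3R,4R,5E)-4,7-bis(TBSO)-5-methylhepta-1,5-dien-3-yl]oxy}-3-oxo-2-[2-(RA)ethyl]propanoic acid (both C9 epimers) | CC1=C[C@H](O[Si](C)(C)C(C)(C)C)CC(C)(C)[C@H]1CCC(C(=O)O)C(=O)O[C@H](C=C)[C@H](O[Si](C)(C)C(C)(C)C)/C(C)=C/CO[Si](C)(C)C(C)(C)C | intermediate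
23 | 2-[(diethylamino)methyl] derivative of half-ester 22 (Mannich base) | CC1=C[C@H](O[Si](C)(C)C(C)(C)C)CC(C)(C)[C@H]1CCC(CN(CC)CC)(C(=O)O)C(=O)O[C@H](C=C)[C@H](O[Si](C)(C)C(C)(C)C)/C(C)=C/CO[Si](C)(C)C(C)(C)C | intermediate (not isolated)
24 | (3R,4R,5E)-4,7-bis(TBSO)-5-methylhepta-1,5-dien-3-yl 2-methylidene-4-(RA)butanoate | CC1=C[C@H](O[Si](C)(C)C(C)(C)C)CC(C)(C)[C@H]1CCC(=C)C(=O)O[C@H](C=C)[C@H](O[Si](C)(C)C(C)(C)C)/C(C)=C/CO[Si](C)(C)C(C)(C)C | intermediate
25 | (5R)-5-[(1R,2E)-1,4-bis(TBSO)-2-methylbut-2-en-1-yl]-3-[2-(RA)ethyl]furan-2(5H)-one | CC1=C[C@H](O[Si](C)(C)C(C)(C)C)CC(C)(C)[C@H]1CCC1=C[C@@H](OC1=O)[C@H](O[Si](C)(C)C(C)(C)C)/C(C)=C/CO[Si](C)(C)C(C)(C)C | intermediate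
26 | (5Z)-5-[(2E)-4-(TBSO)-2-methylbut-2-en-1-ylidene]-3-[2-(RA)ethyl]furan-2(5H)-one | CC1=C[C@H](O[Si](C)(C)C(C)(C)C)CC(C)(C)[C@H]1CCC1=C/C(=C/C(C)=C/CO[Si](C)(C)C(C)(C)C)OC1=O | intermediate
27 | (5Z)-5-[(2E)-4-hydroxy-2-methylbut-2-en-1-ylidene]-3-{2-[(1R,4R)-4-hydroxy-2,6,6-trimethylcyclohex-2-en-1-yl]ethyl}furan-2(5H)-one | CC1=C[C@H](O)CC(C)(C)[C@H]1CCC1=C/C(=C/C(C)=C/CO)OC1=O | intermediate
28 | (2E)-4-[(2Z)-4-{2-[(1R,4R)-4-hydroxy-2,6,6-trimethylcyclohex-2-en-1-yl]ethyl}-5-oxofuran-2(5H)-ylidene]-3-methylbut-2-enal | CC1=C[C@H](O)CC(C)(C)[C@H]1CCC1=C/C(=C/C(C)=C/C=O)OC1=O | intermediate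
29 | ketoisophorone (2,6,6-trimethylcyclohex-2-ene-1,4-dione) | CC1=CC(=O)CC(C)(C)C1=O | starting material
30 | (4S)-4-hydroxy-2,6,6-trimethylcyclohex-2-en-1-one | CC1=C[C@@H](O)CC(C)(C)C1=O | intermediate
31 | (4S)-2,6,6-trimethyl-4-(TESO)cyclohex-2-en-1-one | CC1=C[C@@H](O[Si](CC)(CC)CC)CC(C)(C)C1=O | intermediate
32 | lithium (4R)-2,6,6-trimethyl-4-(TESO)cyclohex-1-en-1-olate | [Li]OC1=C(C)C[C@@H](O[Si](CC)(CC)CC)CC1(C)C | intermediate (not isolated)
33 | (4R)-2,6,6-trimethyl-4-(TESO)cyclohex-1-en-1-yl trifluoromethanesulfonate | FC(F)(F)S(=O)(=O)OC1=C(C)C[C@@H](O[Si](CC)(CC)CC)CC1(C)C | intermediate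
34 | (2E)-3-methylpent-2-en-4-yn-1-ol | C#C/C(C)=C/CO | starting material
35 | (2E,4E)-3-methyl-5-(tributylstannyl)penta-2,4-dien-1-ol | CCCC[Sn](CCCC)(CCCC)/C=C/C(C)=C/CO | intermediate
36 | (2E,4E)-3-methyl-5-[(4R)-2,6,6-trimethyl-4-(TESO)cyclohex-1-en-1-yl]penta-2,4-dien-1-ol | OC/C=C(C)/C=C/C1=C(C)C[C@@H](O[Si](CC)(CC)CC)CC1(C)C | intermediate
37 | (2E,4E)-5-[(4R)-4-hydroxy-2,6,6-trimethylcyclohex-1-en-1-yl]-3-methylpenta-2,4-dien-1-ol | OC/C=C(C)/C=C/C1=C(C)C[C@@H](O)CC1(C)C | intermediate (not isolated)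
38 | {(2E,4E)-5-[(4R)-4-hydroxy-2,6,6-trimethylcyclohex-1-en-1-yl]-3-methylpenta-2,4-dien-1-yl}triphenylphosphonium bromide | [Br-].c1ccccc1[P+](c1ccccc1)(c1ccccc1)C/C=C(C)/C=C/C1=C(C)C[C@@H](O)CC1(C)C | intermediate
39 | (2E)-4-acetoxy-2-methylbut-2-enal | CC(=O)OC/C=C(\C)C=O | starting material
40 | triphenyl{(2E,4E)-5-[(4R)-4-hydroxy-2,6,6-trimethylcyclohex-1-en-1-yl]-3-methylpenta-2,4-dien-1-ylidene}phosphorane | c1ccccc1P(c1ccccc1)(c1ccccc1)=C/C=C(C)/C=C/C1=C(C)C[C@@H](O)CC1(C)C | intermediate (not isolated)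
41 | (2E,4E,6E,8E)-9-[(4R)-4-hydroxy-2,6,6-trimethylcyclohex-1-en-1-yl]-3,7-dimethylnona-2,4,6,8-tetraen-1-yl acetate [(3R)-3-hydroxyretinyl acetate] | CC(=O)OC/C=C(C)/C=C/C=C(C)/C=C/C1=C(C)C[C@@H](O)CC1(C)C | intermediate
42 | {(2E,4E,6E,8E)-9-[(4R)-4-hydroxy-2,6,6-trimethylcyclohex-1-en-1-yl]-3,7-dimethylnona-2,4,6,8-tetraen-1-yl}triphenylphosphonium bromide | [Br-].c1ccccc1[P+](c1ccccc1)(c1ccccc1)C/C=C(C)/C=C/C=C(C)/C=C/C1=C(C)C[C@@H](O)CC1(C)C | intermediate
43 | triphenyl{(2E,4E,6E,8E)-9-[(4R)-4-hydroxy-2,6,6-trimethylcyclohex-1-en-1-yl]-3,7-dimethylnona-2,4,6,8-tetraen-1-ylidene}phosphorane | c1ccccc1P(c1ccccc1)(c1ccccc1)=C/C=C(C)/C=C/C=C(C)/C=C/C1=C(C)C[C@@H](O)CC1(C)C | intermediate (not isolated)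
44 | CNP0242041.1: (11Z)-ylidene lactone with the (3R,6R)-3-hydroxy-7,8-dihydro ring A half joined through the all-E C12–C7′ polyene to the (3′R)-3′-hydroxy ring B | CC1=C[C@H](O)CC(C)(C)[C@H]1CCC1=C/C(=C/C(C)=C/C=C/C=C(C)/C=C/C=C(C)/C=C/C2=C(C)C[C@@H](O)CC2(C)C)OC1=O | target

**Step count and risks**

Total step count: 26. Longest linear sequence: 14 steps (steps 1–7, 12–17 and 26).

Step 14. Loading of the ruthenium carbene on the C10 vinyl group is slowed by the two branched neighbours C11 and C12, so dimerisation by cross-metathesis or decay of the catalyst may outrun ring closure. The fallback sets out from 12 and returns at 26; it closes the lactone before the C12–C15 arm is attached. Heating 12 with allyl alcohol should give the allyl hydrogen malonate F1. Decarboxylative Mannich methylenation then gives the allyl 2-methylidene ester F2. Ring-closing metathesis of this unhindered diene with the same catalyst gives the 3-substituted furan-2(5H)-one F3. Silylation (TBSOTf, Et3N) gives the 2-silyloxyfuran F4. Its vinylogous Mukaiyama aldol addition to aldehyde 15 (TBSOTf, CH2Cl2, −78 °C) gives the silylated γ-adduct F5 as a diastereomer mixture with the constitution of 25. DBU added to the same flask eliminates silanol to 26.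

Step 4. Facial selectivity of hydride delivery may be poor, because the face anti to the axial C1 methyl group is also the face of the pseudoaxial side chain. The fallback sets out from 6 and returns at 7. The ketone is reduced without regard to selectivity (NaBH4, CeCl3, EtOH) and the epimers are separated. The cis alcohol F6 is inverted by a Mitsunobu reaction (4-nitrobenzoic acid, PPh3, diisopropyl azodicarboxylate) to the 4-nitrobenzoate F7, whose ethanolysis (K2CO3, EtOH) gives 7, so that all material converges on the trans alcohol.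

Step 12. Acylation of the hindered carbinol 21 by the Meldrum's acid derivative may be slow, so decarboxylation of the half-ester or migration of the neighbouring silyl group may compete at the temperature needed. The fallback sets out from 12 and returns at 24. Compound 12 is converted with Me2N=CH2 I in methanol into the methyl 2-methylidene ester F8. Saponification (LiOH, THF/H2O) gives the 2-methylidene acid F9. Yamaguchi esterification (2,4,6-trichlorobenzoyl chloride, Et3N, then 21 and DMAP, toluene, rt) joins it to 21 to give 24 directly.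

**Further compounds**

F1 | step 14 | allyl hydrogen 2-[2-(RA)ethyl]malonate | CC1=C[C@H](O[Si](C)(C)C(C)(C)C)CC(C)(C)[C@H]1CCC(C(=O)O)C(=O)OCC=C
F2 | step 14 | prop-2-en-1-yl 2-methylidene-4-(RA)butanoate | CC1=C[C@H](O[Si](C)(C)C(C)(C)C)CC(C)(C)[C@H]1CCC(=C)C(=O)OCC=C
F3 | step 14 | 3-[2-(RA)ethyl]furan-2(5H)-one | CC1=C[C@H](O[Si](C)(C)C(C)(C)C)CC(C)(C)[C@H]1CCC1=CCOC1=O
F4 | step 14 | tert-butyl({3-[2-(RA)ethyl]furan-2-yl}oxy)dimethylsilane | CC1=C[C@H](O[Si](C)(C)C(C)(C)C)CC(C)(C)[C@H]1CCc1ccoc1O[Si](C)(C)C(C)(C)C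
F5 | step 14 | 5-[(2E)-1,4-bis(TBSO)-2-methylbut-2-en-1-yl]-3-[2-(RA)ethyl]furan-2(5H)-one (diastereomer mixture at C11 and C12) | CC1=C[C@H](O[Si](C)(C)C(C)(C)C)CC(C)(C)[C@H]1CCC1=CC(OC1=O)C(O[Si](C)(C)C(C)(C)C)/C(C)=C/CO[Si](C)(C)C(C)(C)C
F6 | step 4 | ethyl 2-[(1R,4S)-4-hydroxy-2,6,6-trimethylcyclohex-2-en-1-yl]acetate | CC1=C[C@@H](O)CC(C)(C)[C@H]1CC(=O)OCC
F7 | step 4 | (1R,4R)-4-(2-ethoxy-2-oxoethyl)-3,5,5-trimethylcyclohex-2-en-1-yl 4-nitrobenzoate | CC1=C[C@H](OC(=O)c2ccc(cc2)[N+](=O)[O-])CC(C)(C)[C@H]1CC(=O)OCC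
F8 | step 12 | methyl 2-methylidene-4-(RA)butanoate | CC1=C[C@H](O[Si](C)(C)C(C)(C)C)CC(C)(C)[C@H]1CCC(=C)C(=O)OC
F9 | step 12 | 2-methylidene-4-(RA)butanoic acid | CC1=C[C@H](O[Si](C)(C)C(C)(C)C)CC(C)(C)[C@H]1CCC(=C)C(=O)O
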